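**Retrosynthetic overview**

1. Both benzene rings are bought as 1-bromo-3,5-dimethoxybenzene (1); the C16 tether is 1,16-dibromohexadecane (2). Only the macrocycle is built.
2. Both Ar–CH2 bonds are disconnected: Grignard 3 (from 1) plus 2 under Cu catalysis gives the open tetramethyl ether 4.
3. O–Me cleavage with BBr3 (via borate 5) gives the acyclic tetraphenol 6, the presumed biogenetic precursor.
4. The only ring-forming disconnection is the diaryl ether C–O bond: direct dehydrogenative phenol coupling of unprotected 6 (O of one resorcinol to C-4 of the other, via dienone 7) closes the 22-membered ring last and gives grevirobstol B (8).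

Assumption: 8 has no stereocentre and its 22-membered ansa ring is too large for stable planar chirality, so it is achiral and the given SMILES is its full stereochemical description.

**Route**

Step 1
Reactants: 1 1-bromo-3,5-dimethoxybenzene; 2 1,16-dibromohexadecane
Product: 4 1,16-bis(3,5-dimethoxyphenyl)hexadecane, via 3,5-dimethoxyphenylmagnesium bromide 3 (not isolated)
Conditions: 1 (2.6 equiv), Mg, THF, reflux; then 2 (1.0 equiv), Li2CuCl4 (4 mol %), NMP (4 equiv), THF, 0 °C → rt
Reagents that add atoms: none
Why: Kochi-type Cu-catalysed sp2–sp3 Kumada coupling, in which the aryl cuprate formed from 3 displaces both unhindered primary bromides of 2 while the methyl ethers are inert; no stereocentre is formed.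

Step 2
Reactants: 4 1,16-bis(3,5-dimethoxyphenyl)hexadecane
Product: 6 5,5'-(hexadecane-1,16-diyl)bis(benzene-1,3-diol), via tetrakis(dibromoboryl) ether 5 (not isolated)
Conditions: BBr3 (6 equiv), CH2Cl2, −78 °C → rt; then H2O
Reagents that add atoms: none
Why: Lewis-acid aryl methyl ether cleavage (BBr3 demethylation), in which bromide attacks each O-complexed methyl group and the aryl borate 5 is hydrolysed on work-up; the saturated chain is inert and no stereocentre is involved.

Step 3
Reactants: 6 5,5'-(hexadecane-1,16-diyl)bis(benzene-1,3-diol)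
Product: 8 grevirobstol B, via macrocyclic aryloxy dienone 7 (not isolated)
Conditions: [(iPr3tacn)CuCl2] (20 mol %), 2,6-diphenylpyridine (1 equiv), O2 (1 atm), PhMe–1,4-dioxane 9:1, 40 °C, 6 added by syringe pump over 10 h (final 1 mM), stopped at about 50 % conversion
Reagents that add atoms: none
Why: Proposed new method: an aerobic Cu-catalysed dehydrogenative phenol coupling in which a Cu(II)-bound phenoxide/phenoxyl of one resorcinol ring attacks through oxygen the carbon para to OH (C-4) of the other ring, and the resulting dienone 7 tautomerises irreversibly to the diaryl ether; the bulky triazacyclononane ligand shields the ortho carbons and so disfavours C–C and ortho coupling, the symmetry of 6 makes every O→C-4' coupling give the same product, and high dilution favours the 22-membered ring; the closest known reaction type is the Cu/amine/O2 head-to-tail (O to para-C) oxidative coupling of phenols used for poly(phenylene oxide), which tyrosinase-model Cu–triazacyclononane catalysts extend to ortho-unsubstituted phenols; no stereocentre remains in the product.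

**Compound list**

1 | 1-bromo-3,5-dimethoxybenzene | COc1cc(Br)cc(OC)c1 | starting material
2 | 1,16-dibromohexadecane | BrCCCCCCCCCCCCCCCCBr | starting material
3 | 3,5-dimethoxyphenylmagnesium bromide | COc1cc([Mg]Br)cc(OC)c1 | intermediate
4 | 1,16-bis(3,5-dimethoxyphenyl)hexadecane | COc1cc(OC)cc(CCCCCCCCCCCCCCCCc2cc(OC)cc(OC)c2)c1 | intermediate
5 | tetrakis(dibromoboryl) ether of 6 (aryl borate before hydrolysis) | BrB(Br)Oc1cc(OB(Br)Br)cc(CCCCCCCCCCCCCCCCc2cc(OB(Br)Br)cc(OB(Br)Br)c2)c1 | intermediate
6 | 5,5'-(hexadecane-1,16-diyl)bis(benzene-1,3-diol) | Oc1cc(O)cc(CCCCCCCCCCCCCCCCc2cc(O)cc(O)c2)c1 | intermediate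
7 | macrocyclic 4-aryloxy-3-hydroxycyclohexa-2,5-dienone, the keto tautomer of 8 (racemic at the sp3 carbon, which is lost on tautomerisation) | Oc1cc2cc(c1)OC1C(O)=CC(=O)C=C1CCCCCCCCCCCCCCCC2 | intermediate
8 | grevirobstol B | Oc1cc2cc(c1)Oc1c(O)cc(O)cc1CCCCCCCCCCCCCCCC2 | target

**Step count**

Total steps: 3. Longest linear sequence: 3.

**Steps most likely to fail and their fallbacks**

The route has only three steps, so all three are ranked, most risky first.

Step 3 is the main risk. The competing outcomes are C–C coupling to the biaryl isomer, O→C-2' coupling, oligomers, and over-oxidation of the more electron-rich product ring. I expect 15–30 % based on recovered 6. The fallback sets out from 4 and comes back at 8. It replaces the dehydrogenative coupling with an intramolecular Ullmann etherification of a desymmetrised bromo-phenol. NaSEt (1.1 equiv, DMF, 110 °C, unreacted 4 recycled) removes one methyl group and gives 3-[16-(3,5-dimethoxyphenyl)hexadecyl]-5-methoxyphenol F5. Ac2O/pyridine gives 3-[16-(3,5-dimethoxyphenyl)hexadecyl]-5-methoxyphenyl acetate F6, whose acetoxy ring is now the less electron-rich one. NBS (1.0 equiv, MeCN, 0 °C) then brominates only the dimethoxy ring, ortho to the chain and para to OMe, giving 3-[16-(2-bromo-3,5-dimethoxyphenyl)hexadecyl]-5-methoxyphenyl acetate F7. K2CO3/MeOH frees 3-[16-(2-bromo-3,5-dimethoxyphenyl)hexadecyl]-5-methoxyphenol F8. CuI/N,N-dimethylglycine/Cs2CO3 in dioxane at 100 °C and 1 mM closes the ring to tri-O-methylgrevirobstol B F9, and BBr3 (CH2Cl2, −78 °C → rt) gives 8.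

Step 1 may suffer from biaryl homocoupling of 3 and from mono-coupling, since both ends of 2 must react. The fallback sets out from 2 and comes back at 4, with the polarity reversed. Zn dust/LiCl (THF, 50 °C) inserts into both C–Br bonds of 2 to give hexadecane-1,16-diylbis(zinc bromide) F1. A Negishi coupling of F1 with 1 (2.2 equiv, Pd(OAc)2/SPhos, THF, 50 °C) gives 4.

Step 2 is the least risky. The possible problems are incomplete fourfold cleavage and handling of the waxy, air-sensitive tetraphenol after an acidic work-up. The fallback sets out from 2 and comes back at 6, and avoids methyl ethers. Purchased 1-bromo-3,5-bis(benzyloxy)benzene F2 is converted with Mg in THF into 3,5-bis(benzyloxy)phenylmagnesium bromide F3. Coupling of F3 with 2 under the conditions of step 1 gives 1,16-bis[3,5-bis(benzyloxy)phenyl]hexadecane F4. Hydrogenolysis (H2, Pd/C, THF–MeOH, rt) then gives 6 under neutral conditions.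

**Further compounds**

F1 | step 1 | hexadecane-1,16-diylbis(zinc bromide) | Br[Zn]CCCCCCCCCCCCCCCC[Zn]Br
F2 | step 2 | 1-bromo-3,5-bis(benzyloxy)benzene (bought, not made) | Brc1cc(OCc2ccccc2)cc(OCc2ccccc2)c1
F3 | step 2 | 3,5-bis(benzyloxy)phenylmagnesium bromide | Br[Mg]c1cc(OCc2ccccc2)cc(OCc2ccccc2)c1
F4 | step 2 | 1,16-bis[3,5-bis(benzyloxy)phenyl]hexadecane | c1ccccc1COc1cc(OCc2ccccc2)cc(CCCCCCCCCCCCCCCCc2cc(OCc3ccccc3)cc(OCc3ccccc3)c2)c1
F5 | step 3 | 3-[16-(3,5-dimethoxyphenyl)hexadecyl]-5-methoxyphenol | COc1cc(O)cc(CCCCCCCCCCCCCCCCc2cc(OC)cc(OC)c2)c1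
F6 | step 3 | 3-[16-(3,5-dimethoxyphenyl)hexadecyl]-5-methoxyphenyl acetate | COc1cc(OC(C)=O)cc(CCCCCCCCCCCCCCCCc2cc(OC)cc(OC)c2)c1
F7 | step 3 | 3-[16-(2-bromo-3,5-dimethoxyphenyl)hexadecyl]-5-methoxyphenyl acetate | COc1cc(OC(C)=O)cc(CCCCCCCCCCCCCCCCc2cc(OC)cc(OC)c2Br)c1
F8 | step 3 | 3-[16-(2-bromo-3,5-dimethoxyphenyl)hexadecyl]-5-methoxyphenol | COc1cc(O)cc(CCCCCCCCCCCCCCCCc2cc(OC)cc(OC)c2Br)c1
F9 | step 3 | tri-O-methylgrevirobstol B | COc1cc2cc(c1)Oc1c(OC)cc(OC)cc1CCCCCCCCCCCCCCCC2
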